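**Retrosynthetic overview**
1. Target ⇒ 1,2-reduction of an α-methylene cycloheptanone ⇒ one-carbon ring expansion of a 9-ethynyl trans-hydrindan-9-ol. C1 shifts from C9 to the alkyne carbon C10, so the seven-membered ring and the exocyclic methylene form in one step.
2. C12–C13 ⇒ Felkin aldol of the C12 aldehyde (held as its lactol) with methyl isopropenyl ketone, followed by C12 acetylation and reagent-controlled reduction of the C14 ketone.
3. C7–C11 ⇒ O6-tethered vinyl-radical cyclisation of a bromoallyl acetal (from methoxyallene) onto a C7=C8 enone. Exo-face hydrogenation then sets C11.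
4. C5–C4 and C1–C2 ⇒ anti-selective conjugate addition/allylation of (S)-4-hydroxycyclohexenone. C3=C4 ⇒ ring-closing metathesis.
5. Ring order: six-membered carbocycle (bought) → cyclopentene → temporary tetrahydrofuran acetal (opened again) → six-membered ring expanded to the seven-membered ring last.

Assumption: enantiopure (S)-4-hydroxycyclohex-2-en-1-one is taken as a catalogue compound. The target numbering is used for every compound (C1/C5 ring fusion, C3=C4–Me, C6 carbinol, C7 side-chain carbon, C9 carbinol, C10 methylene-bearing carbon, C11 CHMe, C12 CHOAc, C13 CH2, C14 CHOH, C15 isopropenyl carbon). The SMILES is read as (1S,5R,6S,7R,9S,11S,12S,14R) with H-1 and H-5 trans.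

Step 1
Reactants: 1 (S)-4-hydroxycyclohex-2-en-1-one; 2 methoxyallene (1-methoxypropa-1,2-diene)
Product: 3 (S)-4-[(2-bromo-1-methoxyprop-2-en-1-yl)oxy]cyclohex-2-en-1-one (mixed acetal; both epimers at acetal carbon C12)
Conditions: NBS (1.1 equiv), CH2Cl2, −40 to 0 °C
Reagents that add atoms: N-bromosuccinimide, O=C1CCC(=O)N1Br
Why: Bromoalkoxylation (cohalogenation) of an alkoxyallene, in which Br+ adds to the central allene carbon and the C6 hydroxyl traps the oxocarbenium ion, so one operation masks O6 as an ether-type acetal and brings in C11, C12 and the future C11 methyl carbon, while C6 (S) comes unchanged from 1.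

Step 2
Reactants: 3 mixed acetal; 4 isopropenylmagnesium bromide; 5 allyl bromide
Product: 7 (2S,3R,4S)-2-allyl-4-[(2-bromo-1-methoxyprop-2-en-1-yl)oxy]-3-(prop-1-en-2-yl)cyclohexan-1-one, via bromomagnesium enolate 6 (not isolated)
Conditions: 4 (1.3 equiv), CuBr·SMe2 (10 mol %), THF, −78 °C; then 5 (3 equiv), DMPU, −78 to −10 °C
Reagents that add atoms: none
Why: Copper-catalysed conjugate addition followed by enolate allylation (three-component coupling), in which the cuprate attacks C5 anti to the bulky C6 acetal oxygen (sets C5 R) and the enolate is allylated at C1 anti to the new isopropenyl group (sets C1 S), giving the thermodynamically favoured all-trans array that becomes the trans ring fusion.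

Step 3
Reactants: 7 allyl isopropenyl ketone
Product: 8 (3aR,4S,7aS)-4-[(2-bromo-1-methoxyprop-2-en-1-yl)oxy]-3-methyl-1,3a,4,5,6,7a-hexahydro-7H-inden-7-one (trans-fused hydrindenone; C9 ketone; C3=C4 alkene)
Conditions: second-generation Grubbs catalyst (5 mol %), CH2Cl2, 40 °C
Reagents that add atoms: none
Why: Ring-closing metathesis of the diequatorial allyl/isopropenyl pair closes the trisubstituted cyclopentene under neutral conditions that do not epimerise C1, and the 2-bromoalkene is inert to the ruthenium carbene.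

Step 4
Reactants: 8 trans-hydrindenone
Product: 10 (3aR,4S,7aS)-4-[(2-bromo-1-methoxyprop-2-en-1-yl)oxy]-3-methyl-1,3a,4,7a-tetrahydro-7H-inden-7-one (C7=C8 enone), via lithium enolate 9 (not isolated)
Conditions: lithium diisopropylamide (1.05 equiv), THF, −78 °C; then PhS(Cl)=N-t-Bu, −78 °C
Reagents that add atoms: none
Why: Kinetic deprotonation takes a C8 methylene proton rather than the ring-fusion C1–H, and the Mukaiyama sulfinimidoyl chloride dehydrogenation of the lithium enolate gives the enone at −78 °C without palladium (which would insert into the vinyl bromide) and without touching C1.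

Step 5
Reactants: 10 enone
Product: 11 tricyclic keto acetal with a C11 exocyclic methylene (tetrahydrofuran O6–C12H(OMe)–C11(=CH2)–C7 cis-fused at C6/C7 to the trans-hydrindenone; 7R)
Conditions: Bu3SnH (slow addition), AIBN (cat.), benzene, 80 °C
Reagents that add atoms: none
Why: Ueno–Stork-type 5-exo-trig radical cyclisation, in which the vinyl radical from the C11–Br bond is tied to the equatorial O6 and can reach the enone β-carbon C7 only from that face (axial attack), so C7 (R) is set cis to O6 and the resulting α-keto radical is reduced by the stannane.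

Step 6
Reactants: 11 methylene tricycle
Product: 12 tricyclic keto acetal (1S,5R,6S,7R,11S) in which C11 carries H cis to H-6 and H-7 and a methyl group on the concave face
Conditions: H2 (1 atm), RhCl(PPh3)3 (5 mol %), benzene–EtOH, 23 °C
Reagents that add atoms: none
Why: Homogeneous catalytic hydrogenation reduces the 1,1-disubstituted exocyclic alkene and not the trisubstituted ring alkene, and H2 arrives on the convex face of the cis-fused oxabicycle (the face of H-6 and H-7), which sets C11 (S).

Step 7
Reactants: 12 keto acetal; 13 ethynylmagnesium bromide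
Product: 14 9-ethynyl carbinol of 12 (9R; hydroxyl axial and cis to the C7–C11 bond)
Conditions: 13 (1.5 equiv), THF, −78 to 0 °C; then H2O
Reagents that add atoms: none
Why: Grignard 1,2-addition in which the weakly basic acetylide does not enolise the ketone (C1 stays intact) and enters opposite the axial C7–C11 bond, and the new C9 centre is erased again in step 12, so its configuration is not critical.

Step 8
Reactants: 14 ethynyl carbinol acetal
Product: 15 lactol (C12 hemiacetal; both anomers) of 14
Conditions: AcOH–THF–H2O (3:1:1), 40 °C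
Reagents that add atoms: water, O
Why: Acid-catalysed acetal hydrolysis exchanges the anomeric methoxy group for hydroxyl under conditions too mild to ionise the tertiary propargylic alcohol or epimerise C11, and the lactol is the masked C12 aldehyde.

Step 9
Reactants: 15 lactol; 16 3-methylbut-3-en-2-one
Product: 18 β-hydroxy enone (12S) with the side chain CH(CH3)–CH(OH)–CH2–C(=O)–C(CH3)=CH2 at C7 of the 9-ethynyl trans-hydrindene-6,9-diol, via lithium enolate 17 (not isolated)
Conditions: 16 (3.6 equiv), lithium diisopropylamide (3.5 equiv), THF, −78 °C; then 15 (1 equiv), −78 to −40 °C; then H2O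
Reagents that add atoms: none
Why: Aldol addition to the ring-opened hydroxy-aldehyde form of the lithium lactolate (the excess enolate first removes the acidic O–H protons), with Felkin–Anh attack anti to the large ring substituent on C11 giving the 11,12-syn carbinol, C12 (S).

Step 10
Reactants: 18 β-hydroxy enone
Product: 19 C12 acetate of 18
Conditions: Ac2O (1.2 equiv), pyridine, CH2Cl2, 0 °C
Reagents that add atoms: acetic anhydride, CC(=O)OC(C)=O
Why: Chemoselective esterification, because the acyclic C12 hydroxyl reacts much faster than the C6 hydroxyl (flanked by the ring fusion and the axial side chain) or the tertiary C9 hydroxyl, and the absence of DMAP at low temperature avoids β-elimination.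

Step 11
Reactants: 19 β-acetoxy enone
Product: 20 (14R)-allylic alcohol of 19 (12,14-syn)
Conditions: (S)-Me-CBS oxazaborolidine [(S)-1-methyl-3,3-diphenyltetrahydro-1H,3H-pyrrolo[1,2-c][1,3,2]oxazaborole] (0.5 equiv), catecholborane (excess), toluene, −78 °C; then H2O
Reagents that add atoms: none
Why: Corey–Bakshi–Shibata reduction, in which the (S)-catalyst treats the branched alkenyl carbon C15 as the large and C13H2 as the small substituent and gives the (14R) alcohol by 1,2-reduction, while catecholborane at −78 °C leaves alkyne, alkenes and acetate alone.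

Step 12
Reactants: 20 9-ethynyl trans-hydrindan-9-ol with complete side chain
Product: 21 ring-expanded trans-hydroazulenone (C9 ketone; C10 exocyclic methylene; 1S,5R,6S,7R,11S,12S,14R)
Conditions: [(4-CF3C6H4)3P]AuNTf2 (5 mol %), 4 Å molecular sieves, CH2Cl2, 0 to 35 °C
Reagents that add atoms: none
Why: Proposed new method: the π-acidic monovalent gold cation binds the terminal alkyne, the more substituted and more electron-rich C9–C1 σ-bond (not C9–C8) shifts to the internal alkyne carbon C10 with retention at C1 while the carbinol collapses to the C9 ketone (semipinacol 1,2-alkyl shift), and the proton released cleaves the vinyl–gold bond to leave the exocyclic methylene; the shift should be feasible in this six-membered carbinol because the alkynol-to-enone isomerisation is strongly exergonic and because expansion relieves the strain of the trans-fused cyclopentene and the syn-diaxial clash between the C9 hydroxyl and the C7 side chain, an electron-poor phosphine with a non-coordinating anion maximises alkyne activation, and dry conditions suppress Meyer–Schuster isomerisation; the closest known reaction type is the gold-catalysed ring expansion of 1-alkynylcyclopropanols and 1-alkynylcyclobutanols to 2-alkylidenecycloalkanones, which has not been shown for carbinols without small-ring strain.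

Step 13
Reactants: 21 α-methylene cycloheptanone
Product: 22 target CNP0281601.4 (1S,5R,6S,7R,9S,11S,12S,14R)
Conditions: (R)-Me-CBS oxazaborolidine [(R)-1-methyl-3,3-diphenyltetrahydro-1H,3H-pyrrolo[1,2-c][1,3,2]oxazaborole] (0.5 equiv), catecholborane (excess), toluene, −78 °C; then H2O
Reagents that add atoms: none
Why: Corey–Bakshi–Shibata reduction with the enantiomeric catalyst, in which reagent control (alkenyl carbon C10 large, C8H2 small) gives the (9S) allylic alcohol by clean 1,2-reduction of the α-methylene ketone under neutral cold conditions that neither cleave nor migrate the acetate.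

**Compound list**
1 | (S)-4-hydroxycyclohex-2-en-1-one | O=C1C=C[C@@H](O)CC1 | starting material
2 | methoxyallene | COC=C=C | starting material
3 | (S)-4-[(2-bromo-1-methoxyprop-2-en-1-yl)oxy]cyclohex-2-en-1-one (C12 epimers) | O=C1C=C[C@@H](OC(OC)C(Br)=C)CC1 | intermediate
4 | isopropenylmagnesium bromide | CC(=C)[Mg]Br | starting material
5 | allyl bromide | C=CCBr | starting material
6 | bromomagnesium enolate (C9–O, C9=C1) of the C5 isopropenyl adduct | Br[Mg]OC1=C[C@H](C(C)=C)[C@@H](OC(OC)C(Br)=C)CC1 | intermediate (not isolated)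
7 | (2S,3R,4S)-2-allyl-4-[(2-bromo-1-methoxyprop-2-en-1-yl)oxy]-3-(prop-1-en-2-yl)cyclohexan-1-one | C=CC[C@@H]1C(=O)CC[C@H](OC(OC)C(Br)=C)[C@H]1C(C)=C | intermediate
8 | trans-hydrindenone, (3aR,4S,7aS)-4-[(2-bromo-1-methoxyprop-2-en-1-yl)oxy]-3-methyl-1,3a,4,5,6,7a-hexahydro-7H-inden-7-one | C1CC(=O)[C@H]2CC=C(C)[C@@H]2[C@H]1OC(OC)C(Br)=C | intermediate
9 | lithium enolate (C9–O, C8=C9) of 8 | C1C=C(O[Li])[C@H]2CC=C(C)[C@@H]2[C@H]1OC(OC)C(Br)=C | intermediate (not isolated)
10 | C7=C8 enone, (3aR,4S,7aS)-4-[(2-bromo-1-methoxyprop-2-en-1-yl)oxy]-3-methyl-1,3a,4,7a-tetrahydro-7H-inden-7-one | C1=CC(=O)[C@H]2CC=C(C)[C@@H]2[C@H]1OC(OC)C(Br)=C | intermediate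
11 | tricyclic keto acetal with C11 exocyclic methylene (7R, H-6/H-7 cis) | COC3C(=C)[C@H]1CC(=O)[C@H]2CC=C(C)[C@@H]2[C@H]1O3 | intermediate
12 | tricyclic keto acetal (1S,5R,6S,7R,11S) | COC3[C@@H](C)[C@H]1CC(=O)[C@H]2CC=C(C)[C@@H]2[C@H]1O3 | intermediate
13 | ethynylmagnesium bromide | C#C[Mg]Br | starting material
14 | (9R)-9-ethynyl carbinol acetal | COC3[C@@H](C)[C@H]1C[C@](O)(C#C)[C@H]2CC=C(C)[C@@H]2[C@H]1O3 | intermediate
15 | C12 lactol (both anomers) | OC3[C@@H](C)[C@H]1C[C@](O)(C#C)[C@H]2CC=C(C)[C@@H]2[C@H]1O3 | intermediate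
16 | 3-methylbut-3-en-2-one | CC(=O)C(C)=C | starting material
17 | lithium enolate of 16 | [Li]OC(=C)C(C)=C | intermediate (not isolated)
18 | (12S)-β-hydroxy enone, 6,9,12-triol with C14 ketone | C=C(C)C(=O)C[C@H](O)[C@@H](C)[C@H]1C[C@](O)(C#C)[C@H]2CC=C(C)[C@@H]2[C@H]1O | intermediate
19 | C12 acetate of 18 | C=C(C)C(=O)C[C@H](OC(C)=O)[C@@H](C)[C@H]1C[C@](O)(C#C)[C@H]2CC=C(C)[C@@H]2[C@H]1O | intermediate
20 | (14R)-allylic alcohol, substrate of the ring expansion | C=C(C)[C@H](O)C[C@H](OC(C)=O)[C@@H](C)[C@H]1C[C@](O)(C#C)[C@H]2CC=C(C)[C@@H]2[C@H]1O | intermediate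
21 | trans-hydroazulenone with C9 ketone and C10 exocyclic methylene | C=C(C)[C@H](O)C[C@H](OC(C)=O)[C@@H](C)[C@H]1CC(=O)C(=C)[C@H]2CC=C(C)[C@@H]2[C@H]1O | intermediate
22 | CNP0281601.4 | C=C(C)[C@H](O)C[C@H](OC(C)=O)[C@@H](C)[C@H]1C[C@H](O)C(=C)[C@H]2CC=C(C)[C@@H]2[C@H]1O | target

**Totals**
Total step count: 13. Longest linear sequence: 13 steps, from 1 to 22.

**Three steps most likely to fail**

Step 12 (the new ring expansion). The shift may be too slow without small-ring strain. It could also divert to the Meyer–Schuster enal, to C8 migration, or to attack of the ring alkene on the activated alkyne.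

The fallback uses known chemistry only, sets out from 20 and comes back at 21.
- Silylate 20 with t-BuMe2SiOTf and 2,6-lutidine at −78 °C to give the 6,14-bis(tert-butyldimethylsilyl) ether F1.
- Semihydrogenate it (H2, Pd/CaCO3 poisoned with Pb(OAc)2, quinoline) to the 9-vinyl carbinol F2.
- Epoxidise the vinyl group under direction of the only free hydroxyl (VO(acac)2, t-BuOOH) to give the epoxy alcohol F3.
- Rearrange F3 with SnCl4 in CH2Cl2 at −78 °C. This is the semipinacol ring expansion of a 2,3-epoxy alcohol, with C1 migrating anti to the breaking C10–O bond, and it gives the 10-(hydroxymethyl)cycloheptanone F4.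
- Convert F4 with MsCl and Et3N into the primary mesylate F5, and eliminate with DBU to the bis-silylated α-methylene ketone F6.
- Remove both silyl groups with HF·pyridine to reach 21.

Step 9 (aldol on the lactol). The open aldehyde form may be too scarce, the Felkin ratio may be modest with a free alkoxide nearby, and C11 could epimerise.

The fallback sets out from 15 and comes back at 19. It runs the aldol on a true aldehyde with O6 capped.
- Reduce 15 with NaBH4 in MeOH to the 6,9,12-triol F7.
- Silylate the primary and the C6 hydroxyl with Et3SiOTf and 2,6-lutidine to give the 6,12-bis(triethylsilyl) ether F8.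
- Oxidise under Swern conditions ((COCl)2, DMSO, Et3N, −78 to −30 °C). These convert only the primary silyl ether and give the C12 aldehyde F9.
- Add lithium enolate 17 at −78 °C (Felkin control) to obtain the 6-O-silyl aldol F10.
- Acetylate with Ac2O, pyridine and DMAP to the 6-O-silyl C12 acetate F11.
- Cleave the silyl ether with HF·pyridine to rejoin the route at 19.

Step 6 (face selectivity of the hydrogenation). One of the two C12 acetal epimers may shield the convex face and erode the C11 ratio.

The fallback sets out from 11 and comes back at 15. It sets C11 by kinetic protonation instead of hydrogenation.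
- Oxidise 11 with CrO3 and H2SO4 in acetone at 0 °C to the α-methylene-γ-lactone ketone F12.
- Carry out conjugate reduction with [(Ph3P)CuH]6 in wet toluene. Hydride goes to the methylene carbon and the enolate is protonated from the convex face, which gives the 11S methyl lactone ketone F13.
- Add 13 at −78 °C, selectively to the ketone, to give the 9-ethynyl carbinol lactone F14.
- Reduce the lactone with iBu2AlH (2.2 equiv) at −78 °C to lactol 15.

**Further compounds**
F1 | step 12 | 6,14-bis(tert-butyldimethylsilyl) ether of 20 | C=C(C)[C@H](O[Si](C)(C)C(C)(C)C)C[C@H](OC(C)=O)[C@@H](C)[C@H]1C[C@](O)(C#C)[C@H]2CC=C(C)[C@@H]2[C@H]1O[Si](C)(C)C(C)(C)C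
F2 | step 12 | 9-vinyl carbinol | C=C(C)[C@H](O[Si](C)(C)C(C)(C)C)C[C@H](OC(C)=O)[C@@H](C)[C@H]1C[C@](O)(C=C)[C@H]2CC=C(C)[C@@H]2[C@H]1O[Si](C)(C)C(C)(C)C
F3 | step 12 | 9-(oxiran-2-yl) carbinol (epoxy alcohol, C10 epimers) | C=C(C)[C@H](O[Si](C)(C)C(C)(C)C)C[C@H](OC(C)=O)[C@@H](C)[C@H]1C[C@](O)(C3CO3)[C@H]2CC=C(C)[C@@H]2[C@H]1O[Si](C)(C)C(C)(C)C
F4 | step 12 | 10-(hydroxymethyl)cycloheptanone (C10 epimers) | C=C(C)[C@H](O[Si](C)(C)C(C)(C)C)C[C@H](OC(C)=O)[C@@H](C)[C@H]1CC(=O)C(CO)[C@H]2CC=C(C)[C@@H]2[C@H]1O[Si](C)(C)C(C)(C)C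
F5 | step 12 | primary mesylate of F4 | C=C(C)[C@H](O[Si](C)(C)C(C)(C)C)C[C@H](OC(C)=O)[C@@H](C)[C@H]1CC(=O)C(COS(C)(=O)=O)[C@H]2CC=C(C)[C@@H]2[C@H]1O[Si](C)(C)C(C)(C)C
F6 | step 12 | 6,14-bis(tert-butyldimethylsilyl) ether of 21 | C=C(C)[C@H](O[Si](C)(C)C(C)(C)C)C[C@H](OC(C)=O)[C@@H](C)[C@H]1CC(=O)C(=C)[C@H]2CC=C(C)[C@@H]2[C@H]1O[Si](C)(C)C(C)(C)C
F7 | step 9 | 6,9,12-triol | OC[C@@H](C)[C@H]1C[C@](O)(C#C)[C@H]2CC=C(C)[C@@H]2[C@H]1O
F8 | step 9 | 6,12-bis(triethylsilyl) ether of F7 | CC[Si](CC)(CC)OC[C@@H](C)[C@H]1C[C@](O)(C#C)[C@H]2CC=C(C)[C@@H]2[C@H]1O[Si](CC)(CC)CC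
F9 | step 9 | C12 aldehyde with 6-O-triethylsilyl group | O=C[C@@H](C)[C@H]1C[C@](O)(C#C)[C@H]2CC=C(C)[C@@H]2[C@H]1O[Si](CC)(CC)CC
F10 | step 9 | 6-O-triethylsilyl ether of 18 | C=C(C)C(=O)C[C@H](O)[C@@H](C)[C@H]1C[C@](O)(C#C)[C@H]2CC=C(C)[C@@H]2[C@H]1O[Si](CC)(CC)CC
F11 | step 9 | 6-O-triethylsilyl ether of 19 | C=C(C)C(=O)C[C@H](OC(C)=O)[C@@H](C)[C@H]1C[C@](O)(C#C)[C@H]2CC=C(C)[C@@H]2[C@H]1O[Si](CC)(CC)CC
F12 | step 6 | α-methylene-γ-lactone ketone | O=C3C(=C)[C@H]1CC(=O)[C@H]2CC=C(C)[C@@H]2[C@H]1O3
F13 | step 6 | (11S)-methyl lactone ketone | O=C3[C@@H](C)[C@H]1CC(=O)[C@H]2CC=C(C)[C@@H]2[C@H]1O3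
F14 | step 6 | (9R)-9-ethynyl carbinol lactone | O=C3[C@@H](C)[C@H]1C[C@](O)(C#C)[C@H]2CC=C(C)[C@@H]2[C@H]1O3
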